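The meeting decided to split each forecast of mono adduct into two factors: how much starting material is consumed, and what share of that stays as mono adduct.

in all of them: starting material 0.25 M
- spring: reagent 0.093 M; run made earlier
- noon: reagent 0.37 M; run made earlier
- amber: reagent 0.125 M; time 30 h
- blue: reagent 0.250 M; time 30 h
- teal: reagent 1.00 M; time 30 h

| run | time / h | mono adduct / % | starting material / % |
|---|---|---|---|
| spring | 2.50 | 14.6 | 81.0 |
| spring | 8.00 | 16.1 | 74.9 |
| spring | 15.0 | 15.7 | 73.2 |
| spring | 20.0 | 16.0 | 73.1 |
| spring | 30.0 | 16.3 | 71.6 |
| noon | 2.50 | 28.3 | 53.7 |
| noon | 5.00 | 31.1 | 47.1 |
| noon | 8.00 | 34.3 | 44.5 |
| noon | 15.0 | 35.4 | 41.8 |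
| noon | 30.0 | 36.4 | 42.7 |

(each reading ± 1 percentage point)

- mono adduct is meant together with its crystals
- solid, in amounts per volume of the solution: crystals
- the earlier runs were read with a standard deviation of 1 percentage point
- steps under discussion: crystals <-> mono adduct; reagent + mono adduct -> double product + released group; reagent + other mono adduct -> double product + released group; starting material + reagent -> other mono adduct + released group; 2 reagent -> homo dimer; starting material + reagent -> mono adduct + released group

1. final mono adduct, as a percentage of the starting material charged, for each flask in turn (amber, blue, teal)

The first speaker read the last row of each earlier run, where the readings have levelled off. In the spring run 71.6 % of the starting material remained at 30.0 h, with 16.3 % mono adduct, so the share came to 57.4 %. In the noon run 42.7 % remained, with 36.4 % mono adduct, so the share came to 63.5 %.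

The second speaker argued that this gap is of a size that a scatter of 1 percentage point on each reading allows, since the spring run consumed 28.4 %. She therefore proposed one number, the keeping share, meaning the mono adduct found per starting material consumed (a selectivity), taken as the mean reading 60.5 %.

The third speaker objected that a second attack of reagent on mono adduct might take over at a high charge, and that control would then pass from the choice between the two mono adducts to that later step. He was answered that the noon share, at 0.37 M reagent, reads higher than the spring share, so these two readings show no fall of the share with the charge.

The forecast gave 20 %, 31 % and 43 % for amber, blue and teal. Read through the keeping share, its teal value stands for 71.1 % consumed, against its own 76 %. Of the teal flask the forecast says that “longer-lived reagent should erode it somewhat”. The meeting, differing here, kept the share flat for teal.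

The flasks give 20.1 %, 30.0 % and 47.7 % mono adduct for amber, blue and teal.

    crystals ⇌ mono adduct, rate k1*(cs1 - [mono adduct]) while solid is left; crystals form when [mono adduct] > cs1 (solubility = 3.90 mM, k = 5.30 min⁻¹)
    reagent + mono adduct → double product + released group (k = 0.00170 M⁻¹ min⁻¹)
    reagent + other mono adduct → double product + released group (k = 0.0170 M⁻¹ min⁻¹)
    starting material + reagent → other mono adduct + released group (k = 0.0140 M⁻¹ min⁻¹)
    2 reagent → homo dimer (k = 0.0340 M⁻¹ min⁻¹)
    starting material + reagent → mono adduct + released group (k = 0.0220 M⁻¹ min⁻¹)

At 30.0 h the teal flask held 21.8 % starting material, and its mono adduct included 46.1 % crystals. The keeping share times the starting material consumed gives 47.3 % for teal, where the flask stands at 47.7 %. For the blue flask, with 50.9 % starting material left, the same product gives 29.7 %, and the flask stands at 30.0 %.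

(The readings were generated by integration for an exercise.)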